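**Retrosynthetic overview**
Numbering (spiro[5.5]undecane): ring A = C1(CMe2)–C2(HBr)–C3–C4–C5(=CH2)–C6(spiro); ring B = C6–C7–C8(HBr)–C9(Me)(Cl)–C10–C11.
Target ⇒ C8 bromide by SN2 inversion of a chlorohydrin ⇒ anti opening of a C8–C9 epoxide by chloride at C9 ⇒ ring B alkene (10-bromo-β-chamigrene skeleton) ⇒ C8 ketone 13.
13 ⇒ disconnection C10–C11: ring B arises from a spiro-cyclobutanol (C6, C7, C8, C11) whose carbinol carbon C8 carries an isopropenyl group (= C9, C10 and the C9 methyl), by rhodium-catalysed C8–C11 cleavage and recyclisation.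
Enabling feature: in ring B the spiro carbon C6 is flanked by two CH2 groups (C7, C11), so C6–C7–C8–C11 map onto a 3,3-disubstituted cyclobutanol whose two ring bonds at C8 differ only through the chirality of ring A; a chiral ligand chooses between them and so sets the quaternary centre.
Order of rings: the cyclobutane is bought; ring A is closed onto it by a bromonium-assisted cation–enol cyclisation (C1–C6 bond, vicinal quaternary carbons); ring B is formed last by two-carbon ring expansion.

Key step: step 8

Remark: locants in the Why lines are those of the target numbering above; compound names use their own numbering.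
Assumption: one antipode of DTBM-SEGPHOS is taken to select, in carbinol isomer 12, the cyclobutane bond that leads to the (6R) spiro centre; that antipode is the one used.

Step 1
Reactants: 1 methyl 3,3-dimethoxycyclobutane-1-carboxylate
Product: 2 N,3,3-trimethoxy-N-methylcyclobutane-1-carboxamide
Conditions: MeNH(OMe)·HCl, iPrMgCl, THF, −20 → 0 °C
Reagents that add atoms: N,O-dimethylhydroxylamine hydrochloride, CNOC.Cl
Why: Weinreb amide formation by aminolysis of the ester with the chloromagnesium amide made in situ; the dimethyl ketal is inert to the basic medium.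

Step 2
Reactants: 2 N,3,3-trimethoxy-N-methylcyclobutane-1-carboxamide; 3 5-bromo-2-methylpent-2-ene
Product: 5 1-(3,3-dimethoxycyclobutyl)-5-methylhex-4-en-1-one, via Grignard reagent 4 (not isolated)
Conditions: 3, Mg, THF, rt; then 2, THF, 0 °C; H2O quench
Reagents that add atoms: none
Why: Weinreb ketone synthesis, in which the chelated tetrahedral adduct of the homoprenyl Grignard reagent survives until the quench so that only one addition occurs.

Step 3
Reactants: 5 1-(3,3-dimethoxycyclobutyl)-5-methylhex-4-en-1-one
Product: 6 1-(3,3-dimethoxycyclobutyl)-3-[(2S)-3,3-dimethyloxiran-2-yl]propan-1-one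
Conditions: L-fructose-derived Shi ketone (30 mol %), Oxone (KHSO5), K2CO3, Bu4NHSO4 (cat.), MeCN–dimethoxymethane–aq. Na2B4O7 buffer (pH 10.5), 0 °C
Reagents that add atoms: potassium peroxymonosulfate, [K+].[O-]S(=O)(=O)OO
Why: Shi asymmetric epoxidation, in which the chiral dioxirane attacks one face of the trisubstituted alkene through the spiro transition state and should give the (S)-epoxide (the precursor of C2); ketone and ketal are inert at this pH.

Step 4
Reactants: 6 1-(3,3-dimethoxycyclobutyl)-3-[(2S)-3,3-dimethyloxiran-2-yl]propan-1-one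
Product: 8 3-[(4R)-4-bromo-5-hydroxy-5-methylhexanoyl]cyclobutan-1-one, via bromohydrin ketal 7 (not isolated)
Conditions: Li2NiBr4 (0.4 M in THF), 0 °C → rt; then 1 M HCl, THF, rt
Reagents that add atoms: dilithium tetrabromonickelate, [Li+].[Li+].[Ni+2].[Br-].[Br-].[Br-].[Br-]; water, O
Why: SN2 opening of the trisubstituted epoxide by soft bromide at the less substituted carbon with inversion should give the (R)-bromide that becomes C2, and the acidic work-up hydrolyses the dimethyl ketal.

Step 5
Reactants: 8 3-[(4R)-4-bromo-5-hydroxy-5-methylhexanoyl]cyclobutan-1-one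
Product: 9 (8R)-8-bromo-9,9-dimethylspiro[3.5]nonane-2,5-dione
Conditions: SnCl4 (1.5 equiv), CH2Cl2, −78 °C → rt
Reagents that add atoms: none
Why: intramolecular SN1-type α-tert-alkylation of a ketone (cation–enol cyclisation), in which SnCl4 ionises the tertiary alcohol with anchimeric help from the vicinal bromine and only the enol toward the cyclobutane carbon can close a six-membered ring (C1–C6 bond), O-alkylation being reversible under the Lewis acid; the C–Br centre is not touched and C6 is not yet stereogenic.

Step 6
Reactants: 9 (8R)-8-bromo-9,9-dimethylspiro[3.5]nonane-2,5-dione; 10 prop-1-en-2-ylmagnesium bromide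
Product: 11 (8R)-8-bromo-2-hydroxy-9,9-dimethyl-2-(prop-1-en-2-yl)spiro[3.5]nonan-5-one, the isomer with the hydroxyl cis to C9 (the CMe2 carbon) across the cyclobutane
Conditions: 10 (0.5 M in THF, 1.05 equiv), THF, −78 °C; H2O quench
Reagents that add atoms: none
Why: Grignard 1,2-addition, chemoselective for the strained, unhindered cyclobutanone over the neopentylic cyclohexanone; attack anti to the gem-dimethyl-bearing ring carbon should give mainly the carbinol drawn, and the minor carbinol epimer is removed by chromatography.

Step 7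
Reactants: 11 (8R)-8-bromo-2-hydroxy-9,9-dimethyl-2-(prop-1-en-2-yl)spiro[3.5]nonan-5-one
Product: 12 (6R)-6-bromo-5,5-dimethyl-9-methylidene-2-(prop-1-en-2-yl)spiro[3.5]nonan-2-ol, hydroxyl cis to C5 (the CMe2 carbon)
Conditions: Cp2TiMe2 (3 equiv), toluene–THF, 70 °C, dark
Reagents that add atoms: dimethyltitanocene, C[Ti](C)(C1C=CC=C1)C1C=CC=C1
Why: Petasis methylenation, in which the titanium methylidene olefinates the hindered, enolisable ketone under non-basic conditions that spare the secondary bromide; the tertiary alcohol is carried as its titanium alkoxide and freed on work-up.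

Step 8
Reactants: 12 (6R)-6-bromo-5,5-dimethyl-9-methylidene-2-(prop-1-en-2-yl)spiro[3.5]nonan-2-ol
Product: 13 (6R,8R)-8-bromo-3,7,7-trimethyl-11-methylidenespiro[5.5]undecan-2-one (mixture of C3 methyl epimers)
Conditions: [Rh(OH)(cod)]2 (2.5 mol %), DTBM-SEGPHOS (6 mol %, enantiomer giving the 6R spiro centre), toluene, 110 °C
Reagents that add atoms: none
Why: Proposed new method: exchange with Rh–OH gives a monovalent rhodium cyclobutanolate, β-carbon elimination (strain release) cleaves the C8–C11 bond to a neopentyl-type alkylrhodium without β-hydrogen that is tethered to the isopropenyl ketone just formed, conjugate carbometalation forms C10–C11 and the rhodium enolate is protonated by the next molecule of 12. The closest known reaction type is the rhodium/bisphosphine-catalysed enantioselective β-carbon elimination of 3,3-disubstituted tert-cyclobutanols with trapping of the alkylrhodium by a pendant allene to give cyclohexenones with quaternary stereocentres; here the enone released by the cleavage itself is the acceptor. Ring B is closed in the 6-endo-trig mode. The spiro centre C6 is set by which of the two diastereotopic cyclobutane C–C bonds is cleaved, and this is under ligand control because the only other stereocentre (C2) is remote; the bond to the CH2 cis to the C2 bromine must break. The C9 methyl centre formed on protonation is not controlled and is erased in step 9. The step needs ring-bond cleavage over loss of the alkenyl group (secured by ring strain), 6-endo over 5-exo closure (secured by the polarisation of the enone and the unsubstituted β-carbon) and tolerance of the secondary bromide and the exocyclic alkene (both neopentylic and hindered).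

Step 9
Reactants: 13 (6R,8R)-8-bromo-3,7,7-trimethyl-11-methylidenespiro[5.5]undecan-2-one
Product: 14 (6R,8R)-8-bromo-3,7,7-trimethyl-11-methylidenespiro[5.5]undec-2-en-2-yl trifluoromethanesulfonate
Conditions: Tf2O, 2,6-di-tert-butyl-4-methylpyridine, CH2Cl2, 0 °C → rt
Reagents that add atoms: triflic anhydride, O=S(=O)(OS(=O)(=O)C(F)(F)F)C(F)(F)F
Why: enol triflate formation, in which the O-triflyl oxocarbenium ion should lose the C9 proton (Zaitsev direction, the alternative C7 protons being neopentylic) to give the tetrasubstituted enol triflate from both C9 epimers.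

Step 10
Reactants: 14 (6R,8R)-8-bromo-3,7,7-trimethyl-11-methylidenespiro[5.5]undec-2-en-2-yl trifluoromethanesulfonate
Product: 15 (6R,8R)-8-bromo-3,7,7-trimethyl-11-methylidenespiro[5.5]undec-2-ene
Conditions: Pd(OAc)2 (5 mol %), PPh3 (10 mol %), HCO2H, Bu3N, DMF, 60 °C
Reagents that add atoms: none
Why: palladium-catalysed formate reduction of an enol triflate (oxidative addition, decarboxylation of the palladium formate, reductive elimination) should give the trisubstituted ring B alkene, while the hindered secondary alkyl bromide does not undergo oxidative addition.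

Step 11
Reactants: 15 (6R,8R)-8-bromo-3,7,7-trimethyl-11-methylidenespiro[5.5]undec-2-ene
Product: 16 (2R,3S,6R,8R)-8-bromo-2,3-epoxy-3,7,7-trimethyl-11-methylidenespiro[5.5]undecane
Conditions: D-fructose-derived Shi ketone (30 mol %), Oxone (KHSO5, 1.3 equiv), K2CO3, MeCN–dimethoxymethane–aq. buffer (pH 10.5), 0 °C
Reagents that add atoms: potassium peroxymonosulfate, [K+].[O-]S(=O)(=O)OO
Why: Shi asymmetric epoxidation under reagent control should place the oxygen on the face of ring B anti to C5 (syn to C1), a preference expected to be reinforced by a half-chair with C5 pseudoaxial; the electron-rich trisubstituted alkene reacts before the hindered 1,1-disubstituted alkene of ring A.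

Step 12
Reactants: 16 (2R,3S,6R,8R)-8-bromo-2,3-epoxy-3,7,7-trimethyl-11-methylidenespiro[5.5]undecane
Product: 17 (2R,3R,6R,8R)-8-bromo-3-chloro-3,7,7-trimethyl-11-methylidenespiro[5.5]undecan-2-ol
Conditions: HCl (2 M in Et2O, 1.05 equiv), Et2O, −78 → −40 °C
Reagents that add atoms: hydrogen chloride, Cl
Why: acid-promoted epoxide opening (borderline SN2) in which chloride attacks the tertiary C9 of the protonated epoxide with inversion, setting C9 with chlorine anti to the C8 oxygen; at this temperature and stoichiometry the exocyclic alkene should not be hydrochlorinated.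

Step 13
Reactants: 17 (2R,3R,6R,8R)-8-bromo-3-chloro-3,7,7-trimethyl-11-methylidenespiro[5.5]undecan-2-ol
Product: 19 (2R,6R,8S,9R)-2,8-dibromo-9-chloro-1,1,9-trimethyl-5-methylidenespiro[5.5]undecane, via triflate 18 (not isolated)
Conditions: Tf2O, pyridine, CH2Cl2, −78 → −30 °C; then Bu4NBr, toluene, −30 °C → rt
Reagents that add atoms: tetrabutylammonium bromide, CCCC[N+](CCCC)(CCCC)CCCC.[Br-]; triflic anhydride (triflyl group of 18 only), O=S(=O)(OS(=O)(=O)C(F)(F)F)C(F)(F)F
Why: SN2 displacement of a secondary triflate by bromide with inversion places the C8 bromine cis to the C9 chlorine, the net syn arrangement that an anti addition to the alkene cannot give.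

**Compound list**
1 | methyl 3,3-dimethoxycyclobutane-1-carboxylate | COC(=O)C1CC(OC)(OC)C1 | starting material
2 | N,3,3-trimethoxy-N-methylcyclobutane-1-carboxamide | CON(C)C(=O)C1CC(OC)(OC)C1 | intermediate
3 | 5-bromo-2-methylpent-2-ene | CC(C)=CCCBr | starting material
4 | (4-methylpent-3-en-1-yl)magnesium bromide | CC(C)=CCC[Mg]Br | intermediate (not isolated)
5 | 1-(3,3-dimethoxycyclobutyl)-5-methylhex-4-en-1-one | COC1(OC)CC(C1)C(=O)CCC=C(C)C | intermediate
6 | 1-(3,3-dimethoxycyclobutyl)-3-[(2S)-3,3-dimethyloxiran-2-yl]propan-1-one | COC1(OC)CC(C1)C(=O)CC[C@@H]2OC2(C)C | intermediate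
7 | (4R)-4-bromo-1-(3,3-dimethoxycyclobutyl)-5-hydroxy-5-methylhexan-1-one | COC1(OC)CC(C1)C(=O)CC[C@@H](Br)C(C)(C)O | intermediate (not isolated)
8 | 3-[(4R)-4-bromo-5-hydroxy-5-methylhexanoyl]cyclobutan-1-one | O=C1CC(C1)C(=O)CC[C@@H](Br)C(C)(C)O | intermediate
9 | (8R)-8-bromo-9,9-dimethylspiro[3.5]nonane-2,5-dione | O=C1CC[C@@H](Br)C(C)(C)C12CC(=O)C2 | intermediate
10 | prop-1-en-2-ylmagnesium bromide | C=C(C)[Mg]Br | starting material
11 | (8R)-8-bromo-2-hydroxy-9,9-dimethyl-2-(prop-1-en-2-yl)spiro[3.5]nonan-5-one, hydroxyl cis to C9 | O=C1CC[C@@H](Br)C(C)(C)[C@]12C[C@](O)(C(C)=C)C2 | intermediate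
12 | (6R)-6-bromo-5,5-dimethyl-9-methylidene-2-(prop-1-en-2-yl)spiro[3.5]nonan-2-ol, hydroxyl cis to C5 | C=C1CC[C@@H](Br)C(C)(C)[C@]12C[C@](O)(C(C)=C)C2 | intermediate
13 | (6R,8R)-8-bromo-3,7,7-trimethyl-11-methylidenespiro[5.5]undecan-2-one (C3 epimers) | C=C1CC[C@@H](Br)C(C)(C)[C@@]12CCC(C)C(=O)C2 | intermediate
14 | (6R,8R)-8-bromo-3,7,7-trimethyl-11-methylidenespiro[5.5]undec-2-en-2-yl trifluoromethanesulfonate | C=C1CC[C@@H](Br)C(C)(C)[C@@]12CCC(C)=C(OS(=O)(=O)C(F)(F)F)C2 | intermediate
15 | (6R,8R)-8-bromo-3,7,7-trimethyl-11-methylidenespiro[5.5]undec-2-ene | C=C1CC[C@@H](Br)C(C)(C)[C@@]12CCC(C)=CC2 | intermediate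
16 | (2R,3S,6R,8R)-8-bromo-2,3-epoxy-3,7,7-trimethyl-11-methylidenespiro[5.5]undecane | C=C1CC[C@@H](Br)C(C)(C)[C@@]12CC[C@]3(C)O[C@@H]3C2 | intermediate
17 | (2R,3R,6R,8R)-8-bromo-3-chloro-3,7,7-trimethyl-11-methylidenespiro[5.5]undecan-2-ol | C=C1CC[C@@H](Br)C(C)(C)[C@@]12CC[C@@](C)(Cl)[C@H](O)C2 | intermediate
18 | (2R,3R,6R,8R)-8-bromo-3-chloro-3,7,7-trimethyl-11-methylidenespiro[5.5]undecan-2-yl trifluoromethanesulfonate | C=C1CC[C@@H](Br)C(C)(C)[C@@]12CC[C@@](C)(Cl)[C@H](OS(=O)(=O)C(F)(F)F)C2 | intermediate (not isolated)
19 | (2R,6R,8S,9R)-2,8-dibromo-9-chloro-1,1,9-trimethyl-5-methylidenespiro[5.5]undecane | C=C1CC[C@@H](Br)C(C)(C)[C@@]12CC[C@@](C)(Cl)[C@@H](Br)C2 | target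

**Step count and risks**
Total steps: 13. Longest linear sequence: 13 steps (1 → 19); 3 and 10 are commercial fragments added in steps 2 and 6.

Steps most likely to fail:

1. Step 8 (proposed new method). The alkylrhodium may be protonated or undergo a 1,4-rhodium shift before it closes ring B, or the ligand may discriminate poorly between the two cyclobutane bonds. Fallback with known chemistry, setting out from 12 and coming back at 13: photocatalytic ring expansion of the 1-alkenyl cyclobutanol by proton-coupled electron transfer ([Ir(dF(CF3)ppy)2(5,5'-d(CF3)bpy)]PF6, 2,4,6-collidine, catalytic 2,4,6-triisopropylbenzenethiol, CH2Cl2, blue light). The alkoxy radical undergoes β-scission, the primary radical cyclises 6-endo onto the enone and the thiol returns a hydrogen atom. Without catalyst control at C6 this should give 13 together with (6S,8R)-8-bromo-3,7,7-trimethyl-11-methylidenespiro[5.5]undecan-2-one F1, to be separated by chromatography.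

2. Step 13. Backside attack at C8, which is flanked by the fully substituted C9, may lose to elimination or to chloride participation (chloronium return with retention or chlorine migration). Fallback, setting out from 17 and coming back at 19: Dess–Martin oxidation gives (3R,6R,8R)-8-bromo-3-chloro-3,7,7-trimethyl-11-methylidenespiro[5.5]undecan-2-one F2. Reduction with the (R)-Me-CBS oxazaborolidine and catecholborane from the opposite face gives the cis-chlorohydrin (2S,3R,6R,8R)-8-bromo-3-chloro-3,7,7-trimethyl-11-methylidenespiro[5.5]undecan-2-ol F3. Thionyl bromide in diethyl ether without base then converts F3, through its bromosulfite ester F4, into 19 with retention by internal return (SNi), so no backside attack is needed.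

3. Step 5. O-alkylation to a cyclic enol ether or E1 loss of a proton may outrun C-alkylation through the scarcely populated cyclobutylidene enol. Fallback, setting out from 6 and coming back at 9: equilibration to the more substituted enolate (KN(SiMe3)2, 0.95 equiv, THF, −78 → 0 °C) and silylation with tert-butyldimethylsilyl chloride gives the tert-butyldimethylsilyl enol ether of 6 with the double bond to the cyclobutane carbon F5. Opening the epoxide with Li2NiBr4 gives the corresponding (R)-bromohydrin silyl enol ether F6. SnCl4 at −78 °C then ionises the tertiary alcohol and the preformed enol ether attacks through carbon (Mukaiyama-type tert-alkylation); aqueous HCl work-up removes the silyl group and the ketal to give 9.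

Further compounds
F1 | step 8 | (6S,8R)-8-bromo-3,7,7-trimethyl-11-methylidenespiro[5.5]undecan-2-one | C=C1CC[C@@H](Br)C(C)(C)[C@]12CCC(C)C(=O)C2
F2 | step 13 | (3R,6R,8R)-8-bromo-3-chloro-3,7,7-trimethyl-11-methylidenespiro[5.5]undecan-2-one | C=C1CC[C@@H](Br)C(C)(C)[C@@]12CC[C@@](C)(Cl)C(=O)C2
F3 | step 13 | (2S,3R,6R,8R)-8-bromo-3-chloro-3,7,7-trimethyl-11-methylidenespiro[5.5]undecan-2-ol | C=C1CC[C@@H](Br)C(C)(C)[C@@]12CC[C@@](C)(Cl)[C@@H](O)C2
F4 | step 13 | (2S,3R,6R,8R)-8-bromo-3-chloro-3,7,7-trimethyl-11-methylidenespiro[5.5]undecan-2-yl bromosulfite | C=C1CC[C@@H](Br)C(C)(C)[C@@]12CC[C@@](C)(Cl)[C@@H](OS(=O)Br)C2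
F5 | step 5 | tert-butyl{[1-(3,3-dimethoxycyclobutylidene)-3-[(2S)-3,3-dimethyloxiran-2-yl]propyl]oxy}dimethylsilane | COC1(OC)CC(C1)=C(O[Si](C)(C)C(C)(C)C)CC[C@@H]2OC2(C)C
F6 | step 5 | (3R)-3-bromo-6-{[tert-butyl(dimethyl)silyl]oxy}-6-(3,3-dimethoxycyclobutylidene)-2-methylhexan-2-ol | COC1(OC)CC(C1)=C(O[Si](C)(C)C(C)(C)C)CC[C@@H](Br)C(C)(C)O
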